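**Assumptions**
- The target has no stereocentre and no stereogenic double bond, so it is achiral and there is no enantiomer to select.
- The target is drawn as the free bis(hydrogen sulfate), so the last step ends with protonation of the salt on an acid resin.
- Formaldehyde N,N-dimethylhydrazone is taken as a purchased reagent.

**Retrosynthetic overview**
1. C–C disconnection at the ring carbon–CH bond: electrophilic C4 of o-bromanil 1 is joined to the azomethine carbon of formaldehyde N,N-dimethylhydrazone 2, a neutral formyl anion equivalent. Substitution of Br gives quinone 3, which is reduced to catechol 4 and hydrolysed to aldehyde 5.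
2. Aryl O–S disconnection: the formyl group of 5 makes the para OH the more acidic phenol, so it alone is sulfated (6); the aldehyde is then reduced to benzylic alcohol 7.
3. Benzylic O–S disconnection: 7 gives bis-sulfate salt 8, which is protonated to the free acid 9 (target).
4. No ring is formed: the benzene ring and all three bromines come intact from 1.

**Route**

Step 1
Reactants: 1 o-bromanil (3,4,5,6-tetrabromocyclohexa-3,5-diene-1,2-dione); 2 formaldehyde N,N-dimethylhydrazone
Product: 5 2,3,6-tribromo-4,5-dihydroxybenzaldehyde, via quinone hydrazone 3 (not isolated), via catechol hydrazone 4 (not isolated)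
Conditions: 2 (1.05 equiv), 2,6-lutidine (1.1 equiv), CH2Cl2, −78 → 0 °C; then SnCl2·2H2O (1.5 equiv), 2 M aq HCl, THF, 50 °C
Reagents that add atoms: water (O)
Why: Proposed new method: 2 reacts as a neutral aza-enamine through its azomethine carbon, adding to C4 of 1 (the β-carbon of the ene-dione, where heteroatom nucleophiles substitute tetrahalo-o-quinones), and loss of bromide and of the CH proton (addition–elimination, HBr buffered by 2,6-lutidine) gives the donor–acceptor quinone 3, which is deactivated towards a second substitution, after which divalent tin reduces the quinone to catechol 4 and aqueous HCl hydrolyses the hydrazone to 5; the closest known reaction types are the Michael addition of formaldehyde dialkylhydrazones to electron-poor alkenes and the C-substitution of chloranil by enamines, and because C4 and C5 of 1 are equivalent only one regioisomer can form and no stereocentre is created.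

Step 2
Reactants: 5 2,3,6-tribromo-4,5-dihydroxybenzaldehyde
Product: 7 triethylammonium 2,3,5-tribromo-6-hydroxy-4-(hydroxymethyl)phenyl sulfate, via formyl aryl sulfate 6 (not isolated)
Conditions: Et3N (1.0 equiv), SO3·NEt3 (1.15 equiv), DMF, argon, 0 → 40 °C; then H3N·BH3 (0.5 equiv), MeOH, 0 °C → rt; C18 chromatography with triethylammonium bicarbonate buffer
Reagents that add atoms: sulfur trioxide–triethylamine complex (CC[N+](CC)(CC)S(=O)(=O)[O-])
Why: The 4-OH para to the formyl group is a vinylogous carboxylic acid and clearly more acidic than the 5-OH, so one equivalent of Et3N ionises it alone and that phenoxide takes SO3 from the amine complex (regioselective O-sulfation, the same selectivity as in 4-O-alkylation of 3,4-dihydroxybenzaldehyde), after which ammonia borane reduces the hindered aldehyde to the benzylic alcohol (chemoselective hydride reduction) without touching the aryl bromides or the sulfate.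

Step 3
Reactants: 7 triethylammonium 2,3,5-tribromo-6-hydroxy-4-(hydroxymethyl)phenyl sulfate
Product: 9 2,3,5-tribromo-6-hydroxy-4-[(sulfooxy)methyl]phenyl hydrogen sulfate (target), via bis-sulfate ammonium salt 8 (not isolated)
Conditions: SO3·pyridine (1.5 equiv), DMF, 0 °C; then H2O, sulfonic acid cation-exchange resin (H+ form), 0 °C; freeze-dry
Reagents that add atoms: sulfur trioxide–pyridine complex ([O-]S(=O)(=O)[n+]1ccccc1)
Why: Without added base, SO3·pyridine sulfates the primary benzylic alcohol much faster than the remaining phenol, which is electron-poor, un-ionised and flanked by Br and an anionic sulfate (chemoselective O-sulfation), and cation exchange on the acid resin then protonates both sulfate groups while retaining the two amines.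

**Compound list**
1 | 3,4,5,6-tetrabromocyclohexa-3,5-diene-1,2-dione (o-bromanil) | O=C1C(=O)C(Br)=C(Br)C(Br)=C1Br | starting material
2 | formaldehyde N,N-dimethylhydrazone (1,1-dimethyl-2-methylidenehydrazine) | C=NN(C)C | starting material
3 | 3,4,6-tribromo-5-[(E)-(2,2-dimethylhydrazinylidene)methyl]cyclohexa-3,5-diene-1,2-dione | O=C1C(=O)C(Br)=C(Br)C(/C=N/N(C)C)=C1Br | intermediate
4 | 3,4,6-tribromo-5-[(E)-(2,2-dimethylhydrazinylidene)methyl]benzene-1,2-diol | CN(C)/N=C/c1c(Br)c(O)c(O)c(Br)c1Br | intermediate
5 | 2,3,6-tribromo-4,5-dihydroxybenzaldehyde | O=Cc1c(Br)c(O)c(O)c(Br)c1Br | intermediate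
6 | triethylammonium 2,3,5-tribromo-4-formyl-6-hydroxyphenyl sulfate | CC[NH+](CC)CC.O=Cc1c(Br)c(O)c(OS(=O)(=O)[O-])c(Br)c1Br | intermediate
7 | triethylammonium 2,3,5-tribromo-6-hydroxy-4-(hydroxymethyl)phenyl sulfate | CC[NH+](CC)CC.OCc1c(Br)c(O)c(OS(=O)(=O)[O-])c(Br)c1Br | intermediate
8 | pyridinium triethylammonium 2,3,5-tribromo-6-hydroxy-4-[(sulfonatooxy)methyl]phenyl sulfate | CC[NH+](CC)CC.c1cc[nH+]cc1.[O-]S(=O)(=O)OCc1c(Br)c(O)c(OS(=O)(=O)[O-])c(Br)c1Br | intermediate
9 | 2,3,5-tribromo-6-hydroxy-4-[(sulfooxy)methyl]phenyl hydrogen sulfate | O=S(=O)(O)OCc1c(Br)c(O)c(OS(=O)(=O)O)c(Br)c1Br | target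

**Step count**
Total steps: 3. Longest linear sequence: 3 steps.

**Steps most likely to fail, with fallbacks**

Step 1 is the most likely to fail. o-Bromanil is a strong oxidant and a heterodiene, so electron transfer, attack at oxygen or carbonyl, or cycloaddition may compete with C-substitution by the hydrazone. The fallback sets out from 1 and comes back at 5, using a charged nitronate as the formyl anion equivalent and a Nef-type unmasking. Compound 1 is treated with nitromethane and K2CO3 in MeCN at 0 °C, where addition–elimination at C4 gives 3,4,6-tribromo-5-(nitromethyl)cyclohexa-3,5-diene-1,2-dione F1, held as its nitronate and likewise deactivated towards a second substitution. Buffered aqueous TiCl3 with NH4OAc (trivalent titanium) then reduces the quinone to 3,4,6-tribromo-5-(nitromethyl)benzene-1,2-diol F2 and converts its nitronate to the imine, which hydrolyses to 5.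

Step 2 is the second risk. The acidity gap between the two phenols may give only partial regioselectivity, and the two regioisomeric sulfate salts are hard to separate. The fallback sets out from 5 and comes back at 7, using a neutral protected sulfate that can be purified and assigned on silica. Compound 5 is treated with 2,2,2-trichloroethyl chlorosulfate, Et3N (1.0 equiv) and catalytic DMAP in THF at −20 °C to give 2,3,5-tribromo-4-formyl-6-hydroxyphenyl 2,2,2-trichloroethyl sulfate F3, which is freed from any regioisomer by chromatography. NaBH4 in THF/MeOH at 0 °C gives 2,3,5-tribromo-6-hydroxy-4-(hydroxymethyl)phenyl 2,2,2-trichloroethyl sulfate F4. Zn dust with HCO2H/Et3N in MeOH at rt then removes the trichloroethyl group by reductive fragmentation and delivers 7 directly as its triethylammonium salt.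

Step 3 is the third risk. The phenol may be sulfated as well, and the free acid is hydrolytically labile, so it must be kept cold. The fallback sets out from 7 and comes back at 9, masking the phenol so that no chemoselectivity is needed. Compound 7 is treated with Ac2O (1.05 equiv) and Et3N in MeCN at 0 °C, which acylates only the phenoxide and gives triethylammonium 2-(acetyloxy)-3,5,6-tribromo-4-(hydroxymethyl)phenyl sulfate F5. Excess SO3·NEt3 in DMF at rt gives bis(triethylammonium) 2-(acetyloxy)-3,5,6-tribromo-4-[(sulfonatooxy)methyl]phenyl sulfate F6. Concentrated aqueous NH3 at 0 °C removes the acetate, and the acid resin at 0 °C gives 9.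

**Further compounds**
F1 | step 1 | 3,4,6-tribromo-5-(nitromethyl)cyclohexa-3,5-diene-1,2-dione | O=C1C(=O)C(Br)=C(Br)C(C[N+](=O)[O-])=C1Br
F2 | step 1 | 3,4,6-tribromo-5-(nitromethyl)benzene-1,2-diol | [O-][N+](=O)Cc1c(Br)c(O)c(O)c(Br)c1Br
F3 | step 2 | 2,3,5-tribromo-4-formyl-6-hydroxyphenyl 2,2,2-trichloroethyl sulfate | O=Cc1c(Br)c(O)c(OS(=O)(=O)OCC(Cl)(Cl)Cl)c(Br)c1Br
F4 | step 2 | 2,3,5-tribromo-6-hydroxy-4-(hydroxymethyl)phenyl 2,2,2-trichloroethyl sulfate | OCc1c(Br)c(O)c(OS(=O)(=O)OCC(Cl)(Cl)Cl)c(Br)c1Br
F5 | step 3 | triethylammonium 2-(acetyloxy)-3,5,6-tribromo-4-(hydroxymethyl)phenyl sulfate | CC[NH+](CC)CC.CC(=O)Oc1c(Br)c(CO)c(Br)c(Br)c1OS(=O)(=O)[O-]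
F6 | step 3 | bis(triethylammonium) 2-(acetyloxy)-3,5,6-tribromo-4-[(sulfonatooxy)methyl]phenyl sulfate | CC[NH+](CC)CC.CC[NH+](CC)CC.CC(=O)Oc1c(Br)c(COS(=O)(=O)[O-])c(Br)c(Br)c1OS(=O)(=O)[O-]
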